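**Retrosynthetic overview**

1. Locants follow 2,3,6,7-tetrahydro-1-benzofuran (O1, C2, C3, C3a, C4–C7, C7a). Last operations: the phenol is freed from its silyl ether and C6–OH is made from a C6 boronic ester with retention.
2. Key disconnection: the cyclohexadiene ring is opened at C6–C7 (retro-6π-electrocyclisation) to the hexatriene C7=C7a–C3a=C4(OMe)–C5=C6. The oxolane ring is then opened at C3a–C7a (retro-Heck) and C4–C5 is cut (retro-carbopalladation), leaving enyne 15 and alkenyl bromide 17.
3. Enabling feature: the ring-fusion enol ether C7a=C3a is conjugated with the enol ether C4(OMe)=C5 and flanked by the sp3 pair C6/C7, which is a cyclohexa-1,3-diene retron. Its tetrasubstituted C3a=C4(OMe) unit is the syn adduct of a methoxyalkyne, and C7a carries both O1 and the C7 acyl arm, i.e. an O-tethered vinylogous ester.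
4. 15 comes from oxa-Michael addition of diol 10 to ynone 14. 10 (C2, C3) comes from Jacobsen epoxidation of a (Z)-styrenyl carbinol and alkoxide-directed opening with a methoxyethynyl alane.
5. Ring order: oxolane ring first (C3a–C7a), cyclohexadiene ring second (C6–C7), both in step 10.

Key step: step 10

Remark: the target loses water across C6–C7 very easily to give an aromatic benzofuran, so the C6 oxygen is carried as a boronic ester and every step after step 10 is run cold and near neutrality; 1, 3, 7, 11, 12 and 16 are taken as commercial.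

**Route**

Step 1
Reactants: 1 methyl 4-hydroxy-3-iodobenzoate
Product: 2 methyl 4-[(tert-butyldimethylsilyl)oxy]-3-iodobenzoate
Conditions: TBSCl, imidazole, DMF, rt
Reagents that add atoms: tert-butyldimethylsilyl chloride, CC(C)(C)[Si](C)(C)Cl
Why: O-silylation of the phenol keeps it from cyclising onto the alkyne in step 2 and from quenching the organometallic reagents later; no stereocentre is involved.

Step 2
Reactants: 2 methyl 4-[(tert-butyldimethylsilyl)oxy]-3-iodobenzoate; 3 2-methylbut-3-yn-2-ol
Product: 4 methyl 4-[(tert-butyldimethylsilyl)oxy]-3-(3-hydroxy-3-methylbut-1-yn-1-yl)benzoate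
Conditions: Pd(PPh3)2Cl2 (2 mol %), CuI (4 mol %), Et3N, THF, rt
Reagents that add atoms: none
Why: Sonogashira coupling of an aryl iodide with a terminal alkyne is reliable next to an ortho silyloxy group and tolerates the ester and the free tertiary alcohol.

Step 3
Reactants: 4 methyl 4-[(tert-butyldimethylsilyl)oxy]-3-(3-hydroxy-3-methylbut-1-yn-1-yl)benzoate
Product: 5 methyl 4-[(tert-butyldimethylsilyl)oxy]-3-[(1Z)-3-hydroxy-3-methylbut-1-en-1-yl]benzoate
Conditions: H2 (1 atm), Pd/CaCO3 poisoned with Pb(OAc)2, quinoline, EtOAc, rt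
Reagents that add atoms: none
Why: Lindlar semihydrogenation adds hydrogen syn and should stop at the (Z)-alkene, which is needed because a cis-epoxide leads to the trans-2,3 relationship of the oxolane.

Step 4
Reactants: 5 methyl 4-[(tert-butyldimethylsilyl)oxy]-3-[(1Z)-3-hydroxy-3-methylbut-1-en-1-yl]benzoate
Product: 6 methyl 4-[(tert-butyldimethylsilyl)oxy]-3-[(2R,3R)-3-(2-hydroxypropan-2-yl)oxiran-2-yl]benzoate
Conditions: (R,R)-[N,N'-bis(3,5-di-tert-butylsalicylidene)cyclohexane-1,2-diaminato]MnCl (5 mol %, chloride of trivalent manganese), NaOCl (aq., pH 11.3), 4-phenylpyridine N-oxide, CH2Cl2, 0 °C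
Reagents that add atoms: sodium hypochlorite, [Na+].[O-]Cl
Why: Jacobsen–Katsuki epoxidation of a cis-disubstituted aryl alkene sets both epoxide carbons (the later C3 and C2) under catalyst control; the (R,R)-catalyst is chosen by analogy with cis-β-methylstyrene, where it makes the benzylic carbon R.

Step 5
Reactants: 6 methyl 4-[(tert-butyldimethylsilyl)oxy]-3-[(2R,3R)-3-(2-hydroxypropan-2-yl)oxiran-2-yl]benzoate; 7 2-chloro-1,1-dimethoxyethane
Product: 10 methyl 4-[(tert-butyldimethylsilyl)oxy]-3-[(3S,4R)-4,5-dihydroxy-1-methoxy-5-methylhex-1-yn-3-yl]benzoate, via lithium methoxyacetylide 8 (not isolated), via diethyl(methoxyethynyl)aluminium 9 (not isolated)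
Conditions: 7, LiNEt2 (3 equiv), THF, −10 °C; solvent exchange to toluene, Et2AlCl, 0 °C; then 6, 0 °C to rt; Rochelle-salt work-up
Reagents that add atoms: none
Why: Alkynylalane opening of a 2,3-epoxy alcohol delivers the alkynyl group from the aluminium alkoxide to the distal benzylic carbon (the neopentyl C2 is blocked) with inversion, which sets C3 while C2 keeps its oxygen and configuration.

Step 6
Reactants: 11 3-phenylpropanal; 12 ethynylmagnesium bromide
Product: 13 5-phenylpent-1-yn-3-ol (racemic)
Conditions: THF, 0 °C; aq. NH4Cl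
Reagents that add atoms: none
Why: Grignard addition to an aldehyde gives the propargylic alcohol, whose racemic carbinol centre is removed in step 7.

Step 7
Reactants: 13 5-phenylpent-1-yn-3-ol
Product: 14 5-phenylpent-1-yn-3-one
Conditions: Dess–Martin periodinane, NaHCO3, CH2Cl2, 0 °C to rt
Reagents that add atoms: none
Why: Dess–Martin oxidation converts the propargylic alcohol into the terminal ynone under buffered conditions, without base that would polymerise it.

Step 8
Reactants: 10 methyl 4-[(tert-butyldimethylsilyl)oxy]-3-[(3S,4R)-4,5-dihydroxy-1-methoxy-5-methylhex-1-yn-3-yl]benzoate; 14 5-phenylpent-1-yn-3-one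
Product: 15 methyl 4-[(tert-butyldimethylsilyl)oxy]-3-[(3S,4R)-5-hydroxy-1-methoxy-5-methyl-4-{[(1E)-3-oxo-5-phenylpent-1-en-1-yl]oxy}hex-1-yn-3-yl]benzoate
Conditions: PMe3 (10 mol %), 14 (1.05 equiv), CH2Cl2, 0 °C
Reagents that add atoms: none
Why: Phosphine-catalysed oxa-Michael addition of the secondary hydroxyl to the ynone should give the (E)-β-alkoxyenone; the tertiary hydroxyl is too hindered to compete, and the base-stable ynol ether is untouched.

Step 9
Reactants: 16 (E)-2-bromovinylboronic acid MIDA ester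
Product: 17 2-[(E)-2-bromoethenyl]-4,4,5,5-tetramethyl-1,3,2-dioxaborolane
Conditions: pinacol, NaHCO3, MeOH, 45 °C
Reagents that add atoms: pinacol, CC(C)(O)C(C)(C)O
Why: Transesterification of the MIDA boronate gives the pinacol ester, which can be oxidised at the end under mild conditions; the alkene geometry is untouched.

Step 10
Reactants: 15 methyl 4-[(tert-butyldimethylsilyl)oxy]-3-[(3S,4R)-5-hydroxy-1-methoxy-5-methyl-4-{[(1E)-3-oxo-5-phenylpent-1-en-1-yl]oxy}hex-1-yn-3-yl]benzoate; 17 2-[(E)-2-bromoethenyl]-4,4,5,5-tetramethyl-1,3,2-dioxaborolane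
Product: 19 methyl 4-[(tert-butyldimethylsilyl)oxy]-3-[(2R,3R,6R,7R)-2-(2-hydroxypropan-2-yl)-4-methoxy-7-(3-phenylpropanoyl)-6-(4,4,5,5-tetramethyl-1,3,2-dioxaborolan-2-yl)-2,3,6,7-tetrahydro-1-benzofuran-3-yl]benzoate, via hexatriene 18 (not isolated)
Conditions: Pd2(dba)3 (5 mol %), P(2-furyl)3 (20 mol %), Cy2NMe (2 equiv), 17 (1.5 equiv), toluene, 80 °C
Reagents that add atoms: none
Why: Proposed new method: oxidative addition of zerovalent palladium to 17 is followed by syn-carbopalladation of the methoxyalkyne of 15 (alkenyl carbon to the methoxy-bearing C4, palladium to C3a, because C4 is the less hindered and electrophilic alkyne carbon and the tethered enone chelates palladium), 5-exo-trig insertion of the O-linked β-alkoxyenone into the C3a–Pd bond (this forms C3a–C7a and closes the oxolane ring) and syn-β-hydride elimination, which gives the (E,Z,E)-hexatriene 18 with the acyl and boryl groups on the outside. The closest known reaction type is the palladium-catalysed alkenylative cyclisation of 1,6-enynes with alkenyl halides that ends in a 6π-electrocyclisation, which has not been run with a ynol ether as the alkyne and a vinylogous ester as the alkene. Triene 18 then closes the six-membered ring thermally by disrotatory 6π-electrocyclisation (forming C6–C7) and so delivers the C7a=C3a–C4(OMe)=C5 diene directly at the correct oxidation level. The cis relation of C6 and C7 follows stereospecifically from the two outside substituents of the (E,Z,E)-triene, whereas their sense relative to C2/C3 rests on torquoselectivity: the pseudo-axial aryl group at C3 should push the C4 methoxy group to the opposite face, so the C5=C6 arm and both termini bend toward the aryl face and the acyl and boryl groups rotate to the face anti to the aryl group, where the free tertiary hydroxyl at C2 can hydrogen-bond the ketone. The step needs carbopalladation of the alkyne ahead of any direct Heck coupling of 17 with the enone, which the electron-rich unhindered ynol ether and the fast intramolecular trapping should secure, and facial selectivity in the ring closure, which is the less certain point.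

Step 11
Reactants: 19 methyl 4-[(tert-butyldimethylsilyl)oxy]-3-[(2R,3R,6R,7R)-2-(2-hydroxypropan-2-yl)-4-methoxy-7-(3-phenylpropanoyl)-6-(4,4,5,5-tetramethyl-1,3,2-dioxaborolan-2-yl)-2,3,6,7-tetrahydro-1-benzofuran-3-yl]benzoate
Product: 20 methyl 4-[(tert-butyldimethylsilyl)oxy]-3-[(2R,3R,6R,7R)-6-hydroxy-2-(2-hydroxypropan-2-yl)-4-methoxy-7-(3-phenylpropanoyl)-2,3,6,7-tetrahydro-1-benzofuran-3-yl]benzoate
Conditions: NaBO3·4H2O (3 equiv), THF/H2O (1:1), 0 °C, short reaction time
Reagents that add atoms: sodium perborate, [Na+].[O-]OB=O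
Why: Perborate oxidation of the boronic ester moves C6 from boron to oxygen with retention, so the new hydroxyl stays cis to the acyl group, and it is mild enough that the β-hydroxy ketone should not lose water.

Step 12
Reactants: 20 methyl 4-[(tert-butyldimethylsilyl)oxy]-3-[(2R,3R,6R,7R)-6-hydroxy-2-(2-hydroxypropan-2-yl)-4-methoxy-7-(3-phenylpropanoyl)-2,3,6,7-tetrahydro-1-benzofuran-3-yl]benzoate
Product: 21 methyl 4-hydroxy-3-[(2R,3R,6R,7R)-6-hydroxy-2-(2-hydroxypropan-2-yl)-4-methoxy-7-(3-phenylpropanoyl)-2,3,6,7-tetrahydro-1-benzofuran-3-yl]benzoate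
Conditions: TBAF, AcOH (1:1), THF, 0 °C
Reagents that add atoms: none
Why: Acetic acid-buffered fluoride cleaves the aryl silyl ether within minutes without the basicity that would trigger β-elimination, and touches no stereocentre.

**Compound list**

1 | methyl 4-hydroxy-3-iodobenzoate | COC(=O)c1ccc(O)c(I)c1 | starting material
2 | methyl 4-[(tert-butyldimethylsilyl)oxy]-3-iodobenzoate | COC(=O)c1ccc(O[Si](C)(C)C(C)(C)C)c(I)c1 | intermediate
3 | 2-methylbut-3-yn-2-ol | CC(C)(O)C#C | starting material
4 | methyl 4-[(tert-butyldimethylsilyl)oxy]-3-(3-hydroxy-3-methylbut-1-yn-1-yl)benzoate | COC(=O)c1ccc(O[Si](C)(C)C(C)(C)C)c(c1)C#CC(C)(C)O | intermediate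
5 | methyl 4-[(tert-butyldimethylsilyl)oxy]-3-[(1Z)-3-hydroxy-3-methylbut-1-en-1-yl]benzoate | COC(=O)c1ccc(O[Si](C)(C)C(C)(C)C)c(c1)/C=C\C(C)(C)O | intermediate
6 | methyl 4-[(tert-butyldimethylsilyl)oxy]-3-[(2R,3R)-3-(2-hydroxypropan-2-yl)oxiran-2-yl]benzoate (cis-epoxide) | COC(=O)c1ccc(O[Si](C)(C)C(C)(C)C)c(c1)[C@H]2O[C@H]2C(C)(C)O | intermediate
7 | 2-chloro-1,1-dimethoxyethane | COC(CCl)OC | starting material
8 | lithium methoxyacetylide | [Li]C#COC | intermediate (not isolated)
9 | diethyl(methoxyethynyl)aluminium | CC[Al](CC)C#COC | intermediate (not isolated)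
10 | methyl 4-[(tert-butyldimethylsilyl)oxy]-3-[(3S,4R)-4,5-dihydroxy-1-methoxy-5-methylhex-1-yn-3-yl]benzoate | COC(=O)c1ccc(O[Si](C)(C)C(C)(C)C)c(c1)[C@H](C#COC)[C@@H](O)C(C)(C)O | intermediate
11 | 3-phenylpropanal | O=CCCc1ccccc1 | starting material
12 | ethynylmagnesium bromide | C#C[Mg]Br | starting material
13 | 5-phenylpent-1-yn-3-ol (racemic) | C#CC(O)CCc1ccccc1 | intermediate
14 | 5-phenylpent-1-yn-3-one | C#CC(=O)CCc1ccccc1 | intermediate
15 | methyl 4-[(tert-butyldimethylsilyl)oxy]-3-[(3S,4R)-5-hydroxy-1-methoxy-5-methyl-4-{[(1E)-3-oxo-5-phenylpent-1-en-1-yl]oxy}hex-1-yn-3-yl]benzoate | COC(=O)c1ccc(O[Si](C)(C)C(C)(C)C)c(c1)[C@H](C#COC)[C@@H](O/C=C/C(=O)CCc2ccccc2)C(C)(C)O | intermediate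
16 | (E)-2-bromovinylboronic acid MIDA ester | CN1CC(=O)OB(/C=C/Br)OC(=O)C1 | starting material
17 | 2-[(E)-2-bromoethenyl]-4,4,5,5-tetramethyl-1,3,2-dioxaborolane | Br/C=C/B1OC(C)(C)C(C)(C)O1 | intermediate
18 | methyl 4-[(tert-butyldimethylsilyl)oxy]-3-[(2R,3R,4E,5Z)-2-(2-hydroxypropan-2-yl)-4-[(2E)-1-methoxy-3-(4,4,5,5-tetramethyl-1,3,2-dioxaborolan-2-yl)prop-2-en-1-ylidene]-5-(2-oxo-4-phenylbutylidene)oxolan-3-yl]benzoate (acyl cis to the ring oxygen, boryl-vinyl arm cis to C7a) | COC(=O)c1ccc(O[Si](C)(C)C(C)(C)C)c(c1)[C@H]2[C@H](C(C)(C)O)O/C(=C\C(=O)CCc3ccccc3)/C2=C(OC)\C=C\B4OC(C)(C)C(C)(C)O4 | intermediate (not isolated)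
19 | methyl 4-[(tert-butyldimethylsilyl)oxy]-3-[(2R,3R,6R,7R)-2-(2-hydroxypropan-2-yl)-4-methoxy-7-(3-phenylpropanoyl)-6-(4,4,5,5-tetramethyl-1,3,2-dioxaborolan-2-yl)-2,3,6,7-tetrahydro-1-benzofuran-3-yl]benzoate | COC(=O)c1ccc(O[Si](C)(C)C(C)(C)C)c(c1)[C@@H]2C3=C(O[C@H]2C(C)(C)O)[C@H](C(=O)CCc4ccccc4)[C@H](B5OC(C)(C)C(C)(C)O5)C=C3OC | intermediate
20 | methyl 4-[(tert-butyldimethylsilyl)oxy]-3-[(2R,3R,6R,7R)-6-hydroxy-2-(2-hydroxypropan-2-yl)-4-methoxy-7-(3-phenylpropanoyl)-2,3,6,7-tetrahydro-1-benzofuran-3-yl]benzoate | COC(=O)c1ccc(O[Si](C)(C)C(C)(C)C)c(c1)[C@@H]2C3=C(O[C@H]2C(C)(C)O)[C@H](C(=O)CCc4ccccc4)[C@H](O)C=C3OC | intermediate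
21 | methyl 4-hydroxy-3-[(2R,3R,6R,7R)-6-hydroxy-2-(2-hydroxypropan-2-yl)-4-methoxy-7-(3-phenylpropanoyl)-2,3,6,7-tetrahydro-1-benzofuran-3-yl]benzoate | COC(=O)c1ccc(O)c([C@@H]2C3=C(O[C@H]2C(C)(C)O)[C@H](C(=O)CCc2ccccc2)[C@H](O)C=C3OC)c1 | target

**Step count and risks**

Total step count: 12. Longest linear sequence: 9 (steps 1, 2, 3, 4, 5, 8, 10, 11, 12).

Steps most likely to fail:

1. Step 10 (Proposed new method). The alkenylpalladium species may add to the ynol ether in the wrong orientation or couple directly with the enone, 17 may oligomerise, and the electrocyclisation may show poor facial selectivity. The fallback uses known chemistry in separate stages, sets out from 15 and 17 and comes back to the route at 21.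
   - Zinc insertion into 17 (Zn dust, LiCl, THF) should give (E)-2-(pinacolboryl)ethenylzinc bromide F1.
   - Nickel-catalysed alkylative cyclisation of the alkynyl enone 15 with F1 (Ni(cod)2, PPh3, THF, 0 °C) should join C3a to C7a and place the alkenyl group cis to C7a on C4. The zinc enolate and the zinc alkoxide are silylated in the flask with Me3SiCl, which gives the bis(trimethylsilyl) compound F2.
   - Saegusa–Ito oxidation of F2 (Pd(OAc)2, MeCN, rt) should form the C7=C7a enone, and the resulting triene should electrocyclise on warming to the O-trimethylsilyl boronate F3.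
   - Perborate as in step 11 should give the O-trimethylsilyl alcohol F4, and buffered fluoride as in step 12 should remove both silyl ethers to give 21.

2. Step 11. Once the β-hydroxy ketone is unmasked in aqueous perborate, base-induced loss of water across C6–C7 (aromatisation) or retro-aldol cleavage may set in. The fallback moves the boron-to-oxygen exchange into an aprotic medium; it sets out from 19 and comes back at 20. Anhydrous trimethylamine N-oxide in THF (it can also be added to the cooled mixture of step 10) should transfer oxygen to boron without hydroxide or peroxide and give the borate ester F5, which is cleaved to 20 by hydrolysis in pH 7 buffer.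

3. Step 4. Stepwise oxygen transfer with C–C rotation may give trans-epoxide, and the hindered cis-alkene may react with low enantioselectivity. The fallback changes from catalyst-controlled oxo transfer to delivery of the oxidant from a metal bound to the tertiary carbinol: hydroxyl-directed epoxidation of 5 with WO2(acac)2, a chiral bishydroxamic acid ligand and aqueous H2O2 should give 6 directly. It sets out from 5, comes back at 6 and makes no new compound (F0).

**Further compounds**

F1 | step 10 | (E)-2-(4,4,5,5-tetramethyl-1,3,2-dioxaborolan-2-yl)ethenylzinc bromide | Br[Zn]/C=C/B1OC(C)(C)C(C)(C)O1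
F2 | step 10 | methyl 4-[(tert-butyldimethylsilyl)oxy]-3-[(2R,3R)-4-[(2E)-1-methoxy-3-(pinacolboryl)prop-2-en-1-ylidene]-5-[4-phenyl-2-(trimethylsilyloxy)but-1-en-1-yl]-2-[2-(trimethylsilyloxy)propan-2-yl]oxolan-3-yl]benzoate (C5 of the oxolane and the enol ether geometry not defined) | COC(=O)c1ccc(O[Si](C)(C)C(C)(C)C)c(c1)[C@H]2[C@H](C(C)(C)O[Si](C)(C)C)OC(C=C(O[Si](C)(C)C)CCc3ccccc3)/C2=C(OC)\C=C\B4OC(C)(C)C(C)(C)O4
F3 | step 10 | O-trimethylsilyl ether (tertiary carbinol) of 19 | COC(=O)c1ccc(O[Si](C)(C)C(C)(C)C)c(c1)[C@@H]2C3=C(O[C@H]2C(C)(C)O[Si](C)(C)C)[C@H](C(=O)CCc4ccccc4)[C@H](B5OC(C)(C)C(C)(C)O5)C=C3OC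
F4 | step 10 | O-trimethylsilyl ether (tertiary carbinol) of 20 | COC(=O)c1ccc(O[Si](C)(C)C(C)(C)C)c(c1)[C@@H]2C3=C(O[C@H]2C(C)(C)O[Si](C)(C)C)[C@H](C(=O)CCc4ccccc4)[C@H](O)C=C3OC
F5 | step 11 | pinacol borate ester of 20 at the C6 oxygen | COC(=O)c1ccc(O[Si](C)(C)C(C)(C)C)c(c1)[C@@H]2C3=C(O[C@H]2C(C)(C)O)[C@H](C(=O)CCc4ccccc4)[C@H](OB5OC(C)(C)C(C)(C)O5)C=C3OC
F0 | step 4 | none | none
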